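## Retrosynthetic overview

1. The target is a tridepside (ring C is the benzoic acid end with unprimed locants, ring B is primed, ring A is double-primed). The last bond cut is the benzyl ester on ring C, removed by hydrogenolysis.
2. Feature used: in ring A, the C2''-OH beside the carbonyl-bearing C1'' and the C4''-O two carbons further on match the ring oxygen and the 3-alkoxy position of a 3-alkoxyfuran (furan C5, C4, C3, C2 = C2'', C3'', C4'', C5''). C1'' (carbonyl) and C6'' (CH3) are the two alkyne carbons of a but-2-ynoate.
3. Key disconnection: C1''-C2'' and C5''-C6'', by Diels-Alder addition of 3-(benzyloxy)furan to the but-2-ynoate of the ring B-ring C didepside phenol. The hindered C1'' ester is therefore made beforehand from an unhindered alkynoic acid.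
4. Bridge opening: the oxygen must stay on C2'', so C5''-O must break. The C4'' donor is conjugated with C2'' but only cross-conjugated with C5'', so acid would break the wrong bond and give the 4'',5''-dioxygenated ring. The enol ether is therefore hydrolysed to the C4'' ketone, SmI2 cuts the alpha C5''-O bond, and oxidation of the C2'' carbinol lets ring A aromatise.
5. Ring order: rings C and B are preformed, both from orsellinic acid through one common MOM ether and joined by Steglich esterification. Ring A is the only ring formed, and it is formed last.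

Key step: step 10

Remark: the two oxa-bridged intermediates and the hydroxy ketone derived from them are racemic, and their SMILES show one enantiomer. All their stereocentres vanish on aromatisation, and the target is achiral.

## Route

Step 1
Reactants: 1 orsellinic acid (2,4-dihydroxy-6-methylbenzoic acid)
Product: 2 benzyl 2,4-dihydroxy-6-methylbenzoate
Conditions: BnBr (1.05 equiv), KHCO3, DMF, 25 °C
Reagents that add atoms: benzyl bromide, BrCc1ccccc1
Why: Carboxylate SN2 O-alkylation; KHCO3 deprotonates only the carboxylic acid, so both phenols stay free, and the mild temperature avoids decarboxylation of 1.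

Step 2
Reactants: 2 benzyl 2,4-dihydroxy-6-methylbenzoate
Product: 3 benzyl 2-hydroxy-4-(methoxymethoxy)-6-methylbenzoate
Conditions: MOMCl (1.1 equiv), iPr2NEt, CH2Cl2, 0 °C
Reagents that add atoms: chloromethyl methyl ether, COCCl
Why: Selective phenol O-alkylation (MOM ether formation); the C2-OH is hydrogen-bonded to the ester carbonyl and flanked by it, so one equivalent of reagent should react only at the free C4-OH.

Step 3
Reactants: 3 benzyl 2-hydroxy-4-(methoxymethoxy)-6-methylbenzoate
Product: 4 2-hydroxy-4-(methoxymethoxy)-6-methylbenzoic acid (ring B acid)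
Conditions: H2 (1 atm), Pd/C (10 wt %), EtOAc, 25 °C
Reagents that add atoms: none
Why: Catalytic hydrogenolysis of a benzyl ester; the MOM acetal and the arene are inert under these neutral conditions.

Step 4
Reactants: 3 benzyl 2-hydroxy-4-(methoxymethoxy)-6-methylbenzoate
Product: 5 benzyl 2-methoxy-4-(methoxymethoxy)-6-methylbenzoate
Conditions: MeI, K2CO3, DMF, 40 °C
Reagents that add atoms: iodomethane, CI
Why: Williamson ether synthesis; with C4-O blocked, carbonate in a dipolar solvent breaks the chelate and the phenoxide is methylated, while the MOM ether and benzyl ester are stable to base.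

Step 5
Reactants: 5 benzyl 2-methoxy-4-(methoxymethoxy)-6-methylbenzoate
Product: 6 benzyl 4-hydroxy-2-methoxy-6-methylbenzoate (ring C phenol)
Conditions: 3 M aq HCl-THF (1:4), 45 °C
Reagents that add atoms: none
Why: Acid-catalysed acetal hydrolysis of an aryl MOM ether; water traps the methoxymethyl cation before it can alkylate the ring, and the di-ortho-substituted benzyl ester resists dilute acid.

Step 6
Reactants: 4 2-hydroxy-4-(methoxymethoxy)-6-methylbenzoic acid; 6 benzyl 4-hydroxy-2-methoxy-6-methylbenzoate
Product: 7 benzyl 4-[2-hydroxy-4-(methoxymethoxy)-6-methylbenzoyloxy]-2-methoxy-6-methylbenzoate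
Conditions: DCC, DMAP (10 mol %), CH2Cl2, 0 to 25 °C
Reagents that add atoms: none
Why: Steglich esterification, the standard depside coupling; the only free, non-chelated hydroxyl is that of 6, and the chelated, hindered C2'-OH of 4 should not compete.

Step 7
Reactants: 7 benzyl 4-[2-hydroxy-4-(methoxymethoxy)-6-methylbenzoyloxy]-2-methoxy-6-methylbenzoate
Product: 8 benzyl 4-(2,4-dihydroxy-6-methylbenzoyloxy)-2-methoxy-6-methylbenzoate (didepside phenol)
Conditions: 3 M aq HCl-THF (1:4), 45 °C
Reagents that add atoms: none
Why: Acid-catalysed acetal hydrolysis as in step 5; the di-ortho-substituted aryl ester and the benzyl ester are both slow to hydrolyse in dilute acid.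

Step 8
Reactants: 8 benzyl 4-(2,4-dihydroxy-6-methylbenzoyloxy)-2-methoxy-6-methylbenzoate; 9 but-2-ynoic acid
Product: 10 benzyl 4-[4-(but-2-ynoyloxy)-2-hydroxy-6-methylbenzoyloxy]-2-methoxy-6-methylbenzoate
Conditions: DCC, DMAP (5 mol %), CH2Cl2, -10 to 0 °C
Reagents that add atoms: none
Why: Steglich esterification with an unhindered acid; the free 4'-OH is acylated in preference to the chelated 2'-OH, and low temperature with little DMAP suppresses conjugate addition to the ynoate and its isomerisation.

Step 9
Reactants: 11 3-bromofuran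
Product: 12 3-(benzyloxy)furan
Conditions: BnOH (1.5 equiv), CuI (10 mol %), 3,4,7,8-tetramethyl-1,10-phenanthroline (20 mol %), Cs2CO3, toluene, 110 °C, sealed tube; filtration through basic alumina
Reagents that add atoms: benzyl alcohol, OCc1ccccc1
Why: Ullmann-type copper-catalysed C-O coupling of a heteroaryl bromide with a primary alcohol, the reaction type that also turns 3-halofurans into 3-methoxyfuran; a base-only work-up protects the acid-labile product.

Step 10
Reactants: 10 benzyl 4-[4-(but-2-ynoyloxy)-2-hydroxy-6-methylbenzoyloxy]-2-methoxy-6-methylbenzoate; 12 3-(benzyloxy)furan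
Product: 14 benzyl 4-{2-hydroxy-6-methyl-4-[(3-methyl-5-oxo-7-oxabicyclo[2.2.1]hept-2-en-2-yl)carbonyloxy]benzoyloxy}-2-methoxy-6-methylbenzoate (racemic), via oxanorbornadiene enol ether 13 (not isolated)
Conditions: 12 (2 equiv), 2,6-di-tert-butylpyridine (5 mol %), CH2Cl2, 1.2 GPa, 30 °C; then AcOH-NaOAc buffer (1 M, pH 4.7), THF-H2O, 0 to 25 °C
Reagents that add atoms: water, O
Why: This is a normal-electron-demand Diels-Alder (4+2) cycloaddition of an electron-rich 3-alkoxyfuran with an aryl alkynoate, a known pairing that is slow for a beta-methyl alkynoate and is therefore driven by pressure rather than heat, so that neither cycloreversion nor thermal bridge opening should intervene. The intermolecular cycloaddition closes the six-membered carbocycle C1''-C6'' in one event and leaves the furan oxygen as a bridge between C2'' and C5''. Regiochemistry follows the para rule for a 2-donor diene: the benzyloxy group raises the HOMO coefficient at the adjacent furan C2, which bonds to the electrophilic methyl-bearing carbon C6'', so C4''-O ends para to the C1'' carbonyl. The two bridgehead stereocentres are necessarily cis, arise as a racemate and are erased on aromatisation, so no stereocontrol is needed. Because the benzyloxy donor is conjugated with C2'' and only cross-conjugated with C5'', a strong protic or Lewis acid would ionise C2''-O and lead to the 4'',5''-dioxygenated benzoate; the enol ether is therefore hydrolysed in a concentrated weak-acid buffer, since protonation at C3'' is general-acid catalysed whereas bridge ionisation needs prior O-protonation. The resulting C4'' ketone places C5''-O alpha to a carbonyl and so fixes which bridge bond is cut in step 11.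

Step 11
Reactants: 14 oxa-bridged keto ester (racemic)
Product: 15 benzyl 4-{2-hydroxy-4-[(6-hydroxy-2-methyl-4-oxocyclohex-1-en-1-yl)carbonyloxy]-6-methylbenzoyloxy}-2-methoxy-6-methylbenzoate (racemic)
Conditions: SmI2 (2.2 equiv, 0.1 M in THF), MeOH (10 equiv), THF, -78 °C; pH 7 phosphate buffer quench; crude 15 used at once
Reagents that add atoms: none
Why: SmI2 alpha-deoxygenation of an alpha-alkoxy ketone, the reaction type known for reductive oxa-bridge opening of 7-oxabicyclo[2.2.1]heptan-2-ones; only C5''-O is alpha to the ketone (and gamma to the enoate), so the oxygen stays on C2'' with its configuration unchanged, and methanol should protonate the samarium enolate before it can relay charge through C6''=C1''.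

Step 12
Reactants: 15 hydroxy keto ester (racemic)
Product: 17 benzyl 4-[4-(2,4-dihydroxy-6-methylbenzoyloxy)-2-hydroxy-6-methylbenzoyloxy]-2-methoxy-6-methylbenzoate, via cyclohexenedione 16 (not isolated)
Conditions: DMP (1.2 equiv), NaHCO3 (5 equiv), CH2Cl2, 0 °C
Reagents that add atoms: none
Why: Dess-Martin oxidation of a beta-hydroxy ketone to a 1,3-diketone; 16 is the diketo tautomer of a resorcinol and should enolise at once to aromatic ring A with the former bridge oxygen as the chelated C2''-OH.

Step 13
Reactants: 17 tridepside benzyl ester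
Product: 18 4-[4-(2,4-dihydroxy-6-methylbenzoyloxy)-2-hydroxy-6-methylbenzoyloxy]-2-methoxy-6-methylbenzoic acid (CNP0283563.0)
Conditions: H2 (1 atm), Pd/C (10 wt %), EtOAc, 25 °C
Reagents that add atoms: none
Why: Catalytic hydrogenolysis of the benzyl ester; the aryl esters, methyl ether and phenols are inert, and the neutral medium avoids transesterification of the depside links.

## Compound list

1 | orsellinic acid | Cc1cc(O)cc(O)c1C(=O)O | starting material
2 | benzyl 2,4-dihydroxy-6-methylbenzoate | Cc1cc(O)cc(O)c1C(=O)OCc1ccccc1 | intermediate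
3 | benzyl 2-hydroxy-4-(methoxymethoxy)-6-methylbenzoate | COCOc1cc(C)c(C(=O)OCc2ccccc2)c(O)c1 | intermediate
4 | 2-hydroxy-4-(methoxymethoxy)-6-methylbenzoic acid | COCOc1cc(C)c(C(=O)O)c(O)c1 | intermediate
5 | benzyl 2-methoxy-4-(methoxymethoxy)-6-methylbenzoate | COCOc1cc(C)c(C(=O)OCc2ccccc2)c(OC)c1 | intermediate
6 | benzyl 4-hydroxy-2-methoxy-6-methylbenzoate | COc1cc(O)cc(C)c1C(=O)OCc1ccccc1 | intermediate
7 | didepside MOM ether | COCOc1cc(C)c(C(=O)Oc2cc(C)c(C(=O)OCc3ccccc3)c(OC)c2)c(O)c1 | intermediate
8 | didepside phenol | Cc1cc(O)cc(O)c1C(=O)Oc1cc(C)c(C(=O)OCc2ccccc2)c(OC)c1 | intermediate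
9 | but-2-ynoic acid | CC#CC(=O)O | starting material
10 | didepside but-2-ynoate | CC#CC(=O)Oc1cc(C)c(C(=O)Oc2cc(C)c(C(=O)OCc3ccccc3)c(OC)c2)c(O)c1 | intermediate
11 | 3-bromofuran | Brc1ccoc1 | starting material
12 | 3-(benzyloxy)furan | c1cc(OCc2ccccc2)co1 | intermediate
13 | didepside 5-(benzyloxy)-3-methyl-7-oxabicyclo[2.2.1]hepta-2,5-diene-2-carboxylate (racemic, not isolated) | CC1=C(C(=O)Oc3cc(C)c(C(=O)Oc4cc(C)c(C(=O)OCc5ccccc5)c(OC)c4)c(O)c3)[C@H]2C=C(OCc3ccccc3)[C@@H]1O2 | intermediate
14 | didepside 3-methyl-5-oxo-7-oxabicyclo[2.2.1]hept-2-ene-2-carboxylate (racemic) | CC1=C(C(=O)Oc3cc(C)c(C(=O)Oc4cc(C)c(C(=O)OCc5ccccc5)c(OC)c4)c(O)c3)[C@H]2CC(=O)[C@@H]1O2 | intermediate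
15 | didepside 6-hydroxy-2-methyl-4-oxocyclohex-1-ene-1-carboxylate (racemic) | CC1=C(C(=O)Oc2cc(C)c(C(=O)Oc3cc(C)c(C(=O)OCc4ccccc4)c(OC)c3)c(O)c2)[C@H](O)CC(=O)C1 | intermediate
16 | didepside 2-methyl-4,6-dioxocyclohex-1-ene-1-carboxylate (not isolated) | CC1=C(C(=O)Oc2cc(C)c(C(=O)Oc3cc(C)c(C(=O)OCc4ccccc4)c(OC)c3)c(O)c2)C(=O)CC(=O)C1 | intermediate
17 | tridepside benzyl ester | Cc1cc(O)cc(O)c1C(=O)Oc1cc(C)c(C(=O)Oc2cc(C)c(C(=O)OCc3ccccc3)c(OC)c2)c(O)c1 | intermediate
18 | CNP0283563.0 | COc1cc(OC(=O)c2c(C)cc(OC(=O)c3c(C)cc(O)cc3O)cc2O)cc(C)c1C(=O)O | target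

## Step count and risks

Total step count: 13.
Longest linear sequence: 11 steps from 1 (steps 1, 2, 4, 5, 6, 7, 8, 10, 11, 12, 13).

**Step 10.** The cycloaddition may be too slow for the beta-methyl alkynoate. Alternatively, the vinylogous acetal C4''(OBn)=C3''-C2''-O may ionise before C3'' is protonated, which would open the bridge at the wrong bond.

Fallback, from 8 back to 17: the dienophile is changed from the alkyne to its more reactive allene isomer, which forms the same two bonds. Phenol 8 is esterified with but-3-ynoic acid (DCC, CH2Cl2, 0 °C) to the didepside but-3-ynoate F1. A trace of Et3N moves the unsaturation to give the didepside buta-2,3-dienoate F2. Furan 12 should add across the activated C1''=C6'' bond of F2 near room temperature to give the 3-methylidene-7-oxanorbornene enol ether F3. In this alkene-type adduct, ionisation of C2''-O no longer leads toward an arene, so the same buffer should give the methylidene ketone F4 cleanly. SmI2 as in step 11 cuts C5''-O, and protonation of the dienolate gives the hydroxy enone F5. Dess-Martin oxidation of its C2'' carbinol gives a beta-keto ester that tautomerises to 17.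

**Step 11.** After C5''-O scission, the samarium enolate may pass its charge through C6''=C1'' and expel the C2'' oxygen (net deoxygenation). Electron transfer to the enoate may also compete.

Fallback, from 8 and 4 back to 17: ring A is brought in preformed. Acid 4, already in hand, is coupled a second time (DCC, DMAP, CH2Cl2) with the free 4'-OH of 8 to give the 4''-O-MOM tridepside benzyl ester F6. Aqueous HCl in THF as in step 7 removes the acetal to give 17.

**Step 12.** Loss of water from the beta-hydroxy ketone (aromatisation without the C2'' oxygen) may outrun the oxidation once the hydroxyl is bound to iodine.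

Fallback, from 15 back to 17: the carbinol is masked instead of oxidised, and the ring is dehydrogenated. Et3SiCl and imidazole convert 15 into the triethylsilyl ether F7. DDQ takes hydride from C2''-H of its dienol tautomer, a position activated by the silyloxy group and the conjugated dienol. Loss of a C3'' proton then gives the 2''-O-triethylsilyl tridepside benzyl ester F8. HF·pyridine frees the phenol to give 17.

## Further compounds

F1 | step 10 | benzyl 4-[4-(but-3-ynoyloxy)-2-hydroxy-6-methylbenzoyloxy]-2-methoxy-6-methylbenzoate | C#CCC(=O)Oc1cc(C)c(C(=O)Oc2cc(C)c(C(=O)OCc3ccccc3)c(OC)c2)c(O)c1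
F2 | step 10 | benzyl 4-[4-(buta-2,3-dienoyloxy)-2-hydroxy-6-methylbenzoyloxy]-2-methoxy-6-methylbenzoate | C=C=CC(=O)Oc1cc(C)c(C(=O)Oc2cc(C)c(C(=O)OCc3ccccc3)c(OC)c2)c(O)c1
F3 | step 10 | didepside 5-(benzyloxy)-3-methylidene-7-oxabicyclo[2.2.1]hept-5-ene-2-carboxylate (racemic, endo/exo mixture at C1'') | C=C1C(C(=O)Oc3cc(C)c(C(=O)Oc4cc(C)c(C(=O)OCc5ccccc5)c(OC)c4)c(O)c3)[C@H]2C=C(OCc3ccccc3)[C@@H]1O2
F4 | step 10 | didepside 3-methylidene-5-oxo-7-oxabicyclo[2.2.1]heptane-2-carboxylate (racemic, endo/exo mixture at C1'') | C=C1C(C(=O)Oc3cc(C)c(C(=O)Oc4cc(C)c(C(=O)OCc5ccccc5)c(OC)c4)c(O)c3)[C@H]2CC(=O)[C@@H]1O2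
F5 | step 10 | didepside 6-hydroxy-2-methyl-4-oxocyclohex-2-ene-1-carboxylate (racemic mixture of diastereomers) | CC1=CC(=O)CC(O)C1C(=O)Oc1cc(C)c(C(=O)Oc2cc(C)c(C(=O)OCc3ccccc3)c(OC)c2)c(O)c1
F6 | step 11 | benzyl 4-{2-hydroxy-4-[2-hydroxy-4-(methoxymethoxy)-6-methylbenzoyloxy]-6-methylbenzoyloxy}-2-methoxy-6-methylbenzoate | COCOc1cc(C)c(C(=O)Oc2cc(C)c(C(=O)Oc3cc(C)c(C(=O)OCc4ccccc4)c(OC)c3)c(O)c2)c(O)c1
F7 | step 12 | didepside 2-methyl-4-oxo-6-(triethylsilyloxy)cyclohex-1-ene-1-carboxylate (racemic) | CC1=C(C(=O)Oc2cc(C)c(C(=O)Oc3cc(C)c(C(=O)OCc4ccccc4)c(OC)c3)c(O)c2)[C@H](O[Si](CC)(CC)CC)CC(=O)C1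
F8 | step 12 | benzyl 4-{2-hydroxy-4-[4-hydroxy-2-methyl-6-(triethylsilyloxy)benzoyloxy]-6-methylbenzoyloxy}-2-methoxy-6-methylbenzoate | Cc1cc(O)cc(O[Si](CC)(CC)CC)c1C(=O)Oc1cc(C)c(C(=O)Oc2cc(C)c(C(=O)OCc3ccccc3)c(OC)c2)c(O)c1
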